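**Retrosynthetic overview**
- Target 15 comes from its 3',4'-di-O-benzyl ether 14 by hydrogenolysis.
- The strategy rests on the 4-pyranone ring C (O1, C2, C3, C4, C4a, C8a). O1 and C4a sit on neighbouring carbons of ring A, C4 is a lone carbonyl carbon, and C2–C3 is a two-carbon unit carrying ring B. Ring C is therefore cut at C4a–C4, C4–C3 and O1–C2 into iodophenol 8, carbon monoxide 11 (C4) and aryl alkyne 10.
- Iodophenol 8 comes from 2,3,4,5-tetramethoxyphenol 7 by iodination of its only free ring carbon. Phenol 7 comes from aldehyde 1 by two aldehyde-to-phenol oxidations with methylation and formylation between them.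
- Alkyne 10 comes from aldehyde 9 by one-carbon homologation.
- Ring order: rings A and B are bought as benzenes; ring C is the only ring formed, in step 7.

Key step: step 7

Assumption: the target is a planar, achiral flavone with no stereogenic element, so the structure as drawn is its only stereoisomer and no stereocontrol is needed.

**Step 1**
Reactants: 1 2,3,4-trimethoxybenzaldehyde
Product: 3 2,3,4-trimethoxyphenol, via 2,3,4-trimethoxyphenyl formate 2 (not isolated)
Conditions: 30% H2O2, cat. H2SO4, MeOH, rt
Reagents that add atoms: hydrogen peroxide, OO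
Why: Acid-catalysed Dakin oxidation, in which the peroxide adduct of the aldehyde rearranges with migration of the electron-rich aryl group (Baeyer–Villiger type) to formate 2, which the acidic methanol should cleave to the phenol.

**Step 2**
Reactants: 3 2,3,4-trimethoxyphenol
Product: 4 1,2,3,4-tetramethoxybenzene
Conditions: MeI, K2CO3, acetone, reflux
Reagents that add atoms: iodomethane, CI
Why: Williamson O-methylation of the phenoxide by SN2 on iodomethane, with no competing nucleophilic site.

**Step 3**
Reactants: 4 1,2,3,4-tetramethoxybenzene
Product: 5 2,3,4,5-tetramethoxybenzaldehyde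
Conditions: Cl2CHOMe, TiCl4, CH2Cl2, −10 to 0 °C; then ice-water
Reagents that add atoms: dichloromethyl methyl ether, COC(Cl)Cl; water, O
Why: Rieche formylation, in which the two free ring positions are equivalent by symmetry and each is ortho and para to methoxy groups, so electrophilic substitution followed by hydrolysis can give only one monoaldehyde.

**Step 4**
Reactants: 5 2,3,4,5-tetramethoxybenzaldehyde
Product: 7 2,3,4,5-tetramethoxyphenol, via 2,3,4,5-tetramethoxyphenyl formate 6 (not isolated)
Conditions: mCPBA (1.1 equiv), CH2Cl2, 0 °C to rt; then MeOH, cat. HCl, rt, under argon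
Reagents that add atoms: meta-chloroperoxybenzoic acid, O=C(OO)c1cccc(Cl)c1
Why: Baeyer–Villiger oxidation with migration of the very electron-rich aryl group to formate 6, whose acidic methanolysis releases the phenol, while the near-stoichiometric peracid charge and the absence of base should limit over-oxidation to a quinone.

**Step 5**
Reactants: 7 2,3,4,5-tetramethoxyphenol
Product: 8 2-iodo-3,4,5,6-tetramethoxyphenol
Conditions: NIS (1.05 equiv), MeCN, 0 °C, dark
Reagents that add atoms: N-iodosuccinimide, O=C1CCC(=O)N1I
Why: Electrophilic aromatic iodination, in which the single unsubstituted ring carbon lies ortho to the free hydroxyl, so the regiochemistry is fixed and a mild iodonium source at low temperature should favour substitution over oxidation.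

**Step 6**
Reactants: 9 3,4-bis(benzyloxy)benzaldehyde
Product: 10 1,2-bis(benzyloxy)-4-ethynylbenzene
Conditions: dimethyl (1-diazo-2-oxopropyl)phosphonate, K2CO3, MeOH/THF, 0 °C to rt
Reagents that add atoms: dimethyl (1-diazo-2-oxopropyl)phosphonate, CC(=O)C(=[N+]=[N-])P(=O)(OC)OC
Why: Ohira–Bestmann (Seyferth–Gilbert) homologation, in which methanolysis of the reagent gives the diazomethylphosphonate anion, olefination of the aldehyde gives a diazoalkene, and loss of N2 with a 1,2-hydrogen shift gives the terminal alkyne under conditions that leave benzyl ethers untouched.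

**Step 7**
Reactants: 8 2-iodo-3,4,5,6-tetramethoxyphenol; 10 1,2-bis(benzyloxy)-4-ethynylbenzene (1.3 equiv); 11 carbon monoxide
Product: 14 3',4'-bis(benzyloxy)-5,6,7,8-tetramethoxyflavone, via o-hydroxyaryl ynone 12 (not isolated), via diethylamino enone 13 (not isolated)
Conditions: PdCl2(dppf) (5 mol %), CO (20 bar), Et2NH, 120 °C, autoclave, copper-free
Reagents that add atoms: carbon monoxide (compound 11), [C-]#[O+]
Why: Pd(0) adds oxidatively to the C–I bond of 8, CO inserts to give the aroyl-palladium (new C4a–C4 bond), and amine-assisted transfer of the alkynyl group from 10 followed by reductive elimination gives ynone 12 (new C4–C3 bond). Diethylamine then adds to the ynone to give enaminone 13, and the ortho phenol oxygen attacks the β-carbon and expels the amine, forming O1–C2. The closest known reaction type is the palladium-catalysed carbonylative coupling–cyclisation of o-iodophenols with terminal alkynes to chromones and flavones. The pyranone ring is closed in a 6-endo-trig addition–elimination on the enaminone, not in a 5-exo-dig attack on the ynone, which would give an aurone; no stereocentre is formed. The step needs carbonylative coupling to win over direct Sonogashira coupling and needs six- over five-membered closure; the first is secured by CO pressure, the absence of copper and the doubly ortho-substituted aryl-palladium, which inserts CO readily, and the second by the secondary amine, since the enaminone can only close to the six-membered ring. Regiochemistry is not an issue because iodine occupies the only non-oxygenated ring carbon, so the fully substituted A ring is carried in intact.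

**Step 8**
Reactants: 14 3',4'-bis(benzyloxy)-5,6,7,8-tetramethoxyflavone
Product: 15 3',4'-dihydroxy-5,6,7,8-tetramethoxyflavone (target)
Conditions: H2 (1 atm), 10% Pd/C, THF/MeOH, rt, stopped after uptake of two equivalents
Reagents that add atoms: none
Why: Catalytic hydrogenolysis of the two benzylic C–O bonds, which should leave the aryl methyl ethers and the conjugated chromone untouched at ambient pressure and temperature.

**Compound list**
1 | 2,3,4-trimethoxybenzaldehyde | COc1ccc(C=O)c(OC)c1OC | starting material
2 | 2,3,4-trimethoxyphenyl formate | COc1ccc(OC=O)c(OC)c1OC | intermediate (not isolated)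
3 | 2,3,4-trimethoxyphenol | COc1ccc(O)c(OC)c1OC | intermediate
4 | 1,2,3,4-tetramethoxybenzene | COc1ccc(OC)c(OC)c1OC | intermediate
5 | 2,3,4,5-tetramethoxybenzaldehyde | COc1cc(C=O)c(OC)c(OC)c1OC | intermediate
6 | 2,3,4,5-tetramethoxyphenyl formate | COc1cc(OC=O)c(OC)c(OC)c1OC | intermediate (not isolated)
7 | 2,3,4,5-tetramethoxyphenol | COc1cc(O)c(OC)c(OC)c1OC | intermediate
8 | 2-iodo-3,4,5,6-tetramethoxyphenol | COc1c(OC)c(OC)c(I)c(O)c1OC | intermediate
9 | 3,4-bis(benzyloxy)benzaldehyde | O=Cc1ccc(OCc2ccccc2)c(OCc2ccccc2)c1 | starting material
10 | 1,2-bis(benzyloxy)-4-ethynylbenzene | C#Cc1ccc(OCc2ccccc2)c(OCc2ccccc2)c1 | intermediate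
11 | carbon monoxide | [C-]#[O+] | starting material
12 | 3-[3,4-bis(benzyloxy)phenyl]-1-(2-hydroxy-3,4,5,6-tetramethoxyphenyl)prop-2-yn-1-one | COc1c(OC)c(OC)c(C(=O)C#Cc2ccc(OCc3ccccc3)c(OCc3ccccc3)c2)c(O)c1OC | intermediate (not isolated)
13 | (E)-3-[3,4-bis(benzyloxy)phenyl]-3-(diethylamino)-1-(2-hydroxy-3,4,5,6-tetramethoxyphenyl)prop-2-en-1-one | CCN(CC)/C(=C/C(=O)c1c(O)c(OC)c(OC)c(OC)c1OC)c1ccc(OCc2ccccc2)c(OCc2ccccc2)c1 | intermediate (not isolated)
14 | 3',4'-bis(benzyloxy)-5,6,7,8-tetramethoxyflavone | COc1c(OC)c(OC)c2c(=O)cc(-c3ccc(OCc4ccccc4)c(OCc4ccccc4)c3)oc2c1OC | intermediate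
15 | 3',4'-dihydroxy-5,6,7,8-tetramethoxyflavone, 2-(3,4-dihydroxyphenyl)-5,6,7,8-tetramethoxy-4H-chromen-4-one | COc1c(OC)c(OC)c2c(=O)cc(-c3ccc(O)c(O)c3)oc2c1OC | target

**Totals**
Total step count: 8 steps.
Longest linear sequence: 7 steps (steps 1–5, 7 and 8, from 1 to 15).

**Steps most likely to fail**

1. Step 7. Oxidative addition and CO insertion at the doubly ortho-substituted, electron-rich iodide may be slow. Direct, non-carbonylative coupling with closure to a 2-arylbenzofuran could then compete, as could capture of the aroyl-palladium by diethylamine, five-membered closure of the ynone, or thermal oligomerisation of the alkyne. The fallback sets out from 7 and comes back at 14, building C4 and C3 from an acetyl group instead of CO and an alkyne. Friedel–Crafts C-acetylation of 7 at its only free ring carbon (AcOH, BF3·OEt2, 80 °C) should give 1-(2-hydroxy-3,4,5,6-tetramethoxyphenyl)ethan-1-one F1. Claisen–Schmidt condensation of F1 with aldehyde 9 (KOH, EtOH, rt) should give (E)-3-[3,4-bis(benzyloxy)phenyl]-1-(2-hydroxy-3,4,5,6-tetramethoxyphenyl)prop-2-en-1-one F2. Oxidative cyclisation of F2 with catalytic I2 in DMSO at 120 °C should give 14, and step 8 then follows unchanged.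

2. Step 5. The iodonium source may oxidise the pentaoxygenated phenol, with oxidative demethylation to a quinone, instead of substituting the ring. The fallback sets out from 7 and comes back at 8, replacing electrophilic iodination by directed metalation of a protected phenol. Protection with MOMCl and i-Pr2NEt in CH2Cl2 should give 1,2,3,4-tetramethoxy-5-(methoxymethoxy)benzene F3. Ortho-lithiation with n-BuLi in THF (−78 to 0 °C) at the only ring C–H, flanked by the OMOM and OMe groups, should give [2-(methoxymethoxy)-3,4,5,6-tetramethoxyphenyl]lithium F4. Quenching with I2 at −78 °C should give 1-iodo-2-(methoxymethoxy)-3,4,5,6-tetramethoxybenzene F5, and HCl in MeOH at rt should then release 8.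

3. Step 3. The titanium Lewis acid may cleave a methyl ether next to the new formyl group by chelation, or conversion may be incomplete because the two inner methoxy groups are twisted out of conjugation. The fallback sets out from 4 and comes back at 5, replacing electrophilic formylation by metalation. Ortho-lithiation of 4 with n-BuLi and TMEDA in THF at 0 °C should give (2,3,4,5-tetramethoxyphenyl)lithium F6, and quenching with DMF followed by aqueous work-up should give aldehyde 5.

**Further compounds**
F1 | step 7 | 1-(2-hydroxy-3,4,5,6-tetramethoxyphenyl)ethan-1-one | CC(=O)c1c(O)c(OC)c(OC)c(OC)c1OC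
F2 | step 7 | (E)-3-[3,4-bis(benzyloxy)phenyl]-1-(2-hydroxy-3,4,5,6-tetramethoxyphenyl)prop-2-en-1-one | O=C(/C=C/c1ccc(OCc2ccccc2)c(OCc2ccccc2)c1)c1c(O)c(OC)c(OC)c(OC)c1OC
F3 | step 5 | 1,2,3,4-tetramethoxy-5-(methoxymethoxy)benzene | COCOc1cc(OC)c(OC)c(OC)c1OC
F4 | step 5 | [2-(methoxymethoxy)-3,4,5,6-tetramethoxyphenyl]lithium | [Li]c1c(OCOC)c(OC)c(OC)c(OC)c1OC
F5 | step 5 | 1-iodo-2-(methoxymethoxy)-3,4,5,6-tetramethoxybenzene | COCOc1c(I)c(OC)c(OC)c(OC)c1OC
F6 | step 3 | (2,3,4,5-tetramethoxyphenyl)lithium | [Li]c1cc(OC)c(OC)c(OC)c1OC
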